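**Early instants.** At early times this flask holds one portion of Z, 3.75 mM, in 13.5 mM of G, so G stands in excess. The rest of Z arrives over the next 3.00 min.

| flask | Z | G | remark | time |
|---|---|---|---|---|
| gamma | 15 mM (in portions, 4) | 9 mM | run made earlier; portions every 1.0 min |  |
| delta | 15 mM (in portions, 4) | 20 mM | run made earlier; portions every 1.0 min |  |
| eta | 7.5 mM (in portions, 4) | 13.5 mM | run made earlier; portions every 1.0 min |  |
| flask | 15 mM (in portions, 4) | 13.5 mM | the portions of Z follow each other after 1.0 min, the first at the start | 5.0 h |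

| run | time / h | Z / % | Q / % | D / % |
|---|---|---|---|---|
| gamma | 0.833 | 71.4 | 29.9 | 1.0 |
| gamma | 1.50 | 69.8 | 29.0 | 1.8 |
| gamma | 2.50 | 69.8 | 30.2 | 1.2 |
| gamma | 3.00 | 70.2 | 27.6 | 0.8 |
| gamma | 4.00 | 69.9 | 28.2 | 2.0 |
| delta | 0.333 | 43.8 | 52.2 | 2.9 |
| delta | 1.00 | 42.9 | 51.6 | 1.7 |
| delta | 2.00 | 41.2 | 51.7 | 2.9 |
| delta | 3.00 | 42.3 | 51.6 | 0.7 |
| delta | 4.00 | 42.8 | 50.6 | 3.4 |
| eta | 0.333 | 41.3 | 50.3 | 2.9 |
| eta | 0.667 | 41.8 | 50.1 | 3.6 |
| eta | 1.00 | 43.8 | 50.4 | 2.7 |
| eta | 2.00 | 43.1 | 50.9 | 2.4 |
| eta | 4.00 | 42.6 | 50.9 | 3.5 |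

(scatter of a reading: 1 percentage point)

* why nothing more happens at 5.0 h, or that something still does (it is still moving / G has run out first / all of Z has reacted)
* share of the Z used up at 5.0 h
* Q at 5.0 h, in percent of the Z charged
* D at 5.0 h, in percent of the Z charged

- the analysis behind the earlier runs scatters by 1 percentage point, standard deviation
- a reading or a percentage of Q counts all its forms, free or not
- the reaction counts as stopped when no species that holds the Z changes by six tenths of a point or more over the second half of the time

**The end state.** Those minutes are unseen. The first delta reading, at 0.333 h, already shows Z at 43.8%, and at 4.00 h it reads 42.8%. Each run went flat with Z left, so I took G to be gone. Yet in delta the G found on Q and D came to about 8.61 mM of 20 mM.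

**The scale's zero.** If each G took one Z, this flask would use 90.0% of its Z. To measure the departure, I let G react with Z at a rate proportional to both, against a first-order loss of G. The share reaching Z is then Z/(Z + c), which integrates to: G charged = Z used + c·ln(Z charged/Z left).

Gamma reads 12.5 mM and delta 13.5 mM, but eta, with 7.5 mM of Z, reads 10.8 mM. So I kept the two runs with this flask's Z charge and carried their mean as the loss constant, a fitted lump for the G that does not take a Z, not a measured level of Z: 13.0 mM.

**My reckoning.** Interpolating on G between gamma and delta gave 41.2% of Z used. One correction along the rule gave 42.3%.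

**The forecast.** It said G has run out first, with 43% of Z used, Q 41% and D 2%, on the ground that “A first-order G loss competing with Z fits”. That is 0.70 percentage points above my figure.

**The flask.** It gave G has run out first, with 42.5% of Z used, Q 39.3% and D 1.57%.

    Z + G → Q (k = 64.0 M⁻¹ min⁻¹)
    G + Q → D (k = 43.0 M⁻¹ min⁻¹)
    G + D → L (k = 75.0 M⁻¹ min⁻¹)
    G + L → J (k = 8.50 M⁻¹ min⁻¹)
    G → E (k = 0.290 min⁻¹)
    X ⇌ Q, rate k6*(cs6 - [Q]) while solid is left; crystals form when [Q] > cs6 (solubility = 0.400 mM, k = 11.0 min⁻¹)

**Two clocks.** In this flask at 0.0176 h, the half-life of G by reaction with Z was 2.0 min, and its half-life by turning into E alone was a little longer than that, 2.4 min. At 5.00 h G stood at 0% of its charge, less than the 58% of Z left. Put back into the rule, this flask reads 12.9 mM. The neighbour flask with 6.0 mM of Z and the same G used 62.0% of its Z and reads lower, at 10.1 mM.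

(The earlier runs and the new flask were generated by integration for an exercise; noise was put on by code.)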